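**Retrosynthetic overview**
- The target comes from the free triol by peracetylation and selective cleavage of the two aryl acetates; the triol comes from a 2-(trimethylsilyl)ethyl 6-alkyl-2,4-dihydroxybenzoate by desilylation and loss of the temporary carboxyl on arene C6.
- The strategy rests on the benzene ring with OH on C1 and C3 and the chain C1'–C15' on C5. This meta pattern is the fold of a 3,5,7-trioxo ester whose C7, the carboxyl carbon of a C16 hydroxy acid, becomes arene C5.
- The resorcylate is disconnected to a diketo-dioxinone and 2-(trimethylsilyl)ethanol: acylketene capture, then a C2–C7 aldol condensation that forms the arene C5–C6 bond and the only ring (the benzene ring) in one step.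
- The diketo-dioxinone comes from the dianion of 2,2-dimethyl-6-(2-oxopropyl)-1,3-dioxin-4-one (trimethyldioxinone plus AcCl) and the acyl imidazole of (9Z,11R)-11-silyloxyhexadec-9-enoic acid by a crossed Claisen condensation.
- The acid comes from silylated (R)-oct-1-yn-3-ol (source of C10') and 8-bromooctanoic acid by acetylide alkylation, then Lindlar reduction to the Z C8'=C9' alkene.

Key step: step 6

Remark: (R)-oct-1-yn-3-ol is assumed to be bought in high enantiomeric purity; arene locants are C1/C3 (OH) and C5 (chain C1'–C15'), and the open-chain trioxo ester is numbered from its ester carbonyl C1.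

**Step 1**
Reactants: 1 (R)-oct-1-yn-3-ol
Product: 2 (R)-tert-butyldimethyl(oct-1-yn-3-yloxy)silane
Conditions: TBSCl (1.2 equiv), imidazole (2.5 equiv), DMF, 0 °C to rt
Reagents that add atoms: tert-butyldimethylsilyl chloride, CC(C)(C)[Si](C)(C)Cl
Why: Imidazole-promoted O-silylation of a secondary alcohol breaks no bond at C3, so the R configuration bought with 1 is carried over and the acidic O–H is masked before the acetylide is made.

**Step 2**
Reactants: 2 (R)-tert-butyldimethyl(oct-1-yn-3-yloxy)silane; 3 8-bromooctanoic acid
Product: 4 (R)-11-(tert-butyldimethylsilyloxy)hexadec-9-ynoic acid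
Conditions: 2 (2.2 equiv), n-BuLi (2.1 equiv), THF/DMPU, −78 to 0 °C; then 3 (1.0 equiv), 0 °C to rt; cold 1 M HCl to pH 3; surplus 2 recovered
Reagents that add atoms: none
Why: Acetylide alkylation (SN2 at a primary bromide, accelerated by DMPU) in which the first equivalent of lithium acetylide turns 3 into its unreactive lithium carboxylate and the second displaces bromide, while the non-acidic C11 centre and the silyl ether are untouched.

**Step 3**
Reactants: 4 (R)-11-(tert-butyldimethylsilyloxy)hexadec-9-ynoic acid
Product: 5 (9Z,11R)-11-(tert-butyldimethylsilyloxy)hexadec-9-enoic acid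
Conditions: H2 (1 atm), Pd/CaCO3 poisoned with Pb(OAc)2 (Lindlar catalyst), quinoline, EtOAc, rt, stopped after 1 equiv H2
Reagents that add atoms: none
Why: Lindlar semihydrogenation adds both hydrogens from the catalyst surface to the same face of the alkyne, which should give the Z alkene only, while quinoline suppresses over-reduction and the silyl ether, the acid and the C11 centre are inert.

**Step 4**
Reactants: 6 2,2,6-trimethyl-4H-1,3-dioxin-4-one
Product: 7 2,2-dimethyl-6-(2-oxopropyl)-4H-1,3-dioxin-4-one
Conditions: LiN(SiMe3)2 (1.0 equiv), THF, −78 °C; AcCl (0.5 equiv), −78 °C; 1 M HCl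
Reagents that add atoms: acetyl chloride, CC(=O)Cl
Why: γ-Deprotonation of 6 gives the extended lithium enolate, which is C-acylated at its exocyclic carbon by acetyl chloride (vinylogous Claisen acylation), half of the enolate being spent as base for the more acidic product, hence the stoichiometry.

**Step 5**
Reactants: 5 (9Z,11R)-11-(tert-butyldimethylsilyloxy)hexadec-9-enoic acid; 7 2,2-dimethyl-6-(2-oxopropyl)-4H-1,3-dioxin-4-one
Product: 9 6-[(12Z,14R)-14-(tert-butyldimethylsilyloxy)-2,4-dioxononadec-12-en-1-yl]-2,2-dimethyl-4H-1,3-dioxin-4-one, via acyl imidazole 8 (not isolated)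
Conditions: 5, CDI (1.05 equiv), THF, rt; separately 7 (2.5 equiv), LiN(i-Pr)2 (5.0 equiv), THF, −78 to −40 °C; add solution of 8, −78 to −20 °C; AcOH, −78 °C
Reagents that add atoms: 1,1'-carbonyldiimidazole, O=C(n1ccnc1)n1ccnc1 (gives the imidazolyl group of 8; none of its atoms stay in 9)
Why: CDI activates the acid under neutral conditions as acyl imidazole 8, and the dianion of 7 is acylated at its terminal, most basic carbon in a crossed Claisen condensation, the surplus dianion taking up the imidazole N–H and the acidic 1,3-diketone product, with no stereocentre formed and C14 not enolisable.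

**Step 6**
Reactants: 9 6-[(12Z,14R)-14-(tert-butyldimethylsilyloxy)-2,4-dioxononadec-12-en-1-yl]-2,2-dimethyl-4H-1,3-dioxin-4-one; 10 2-(trimethylsilyl)ethanol
Product: 13 2-(trimethylsilyl)ethyl 6-[(8Z,10R)-10-(tert-butyldimethylsilyloxy)pentadec-8-en-1-yl]-2,4-dihydroxybenzoate, via acylketene 11 (not isolated), via trioxo ester 12 (not isolated)
Conditions: 10 (3 equiv), PhMe, 110 °C; evaporate; Cs2CO3 (3 equiv), i-PrOH/CH2Cl2, rt; then AcOH
Reagents that add atoms: none
Why: At 110 °C the dioxinone of 9 undergoes a retro-hetero-Diels–Alder loss of acetone to acylketene 11, which the excess alcohol 10 intercepts at the ketene carbon to give the open 3,5,7-trioxo ester 12; Cs2CO3 then generates the enolates of 12, the C2 carbon adds to the C7 ketone, and loss of water (E1cB) followed by enolisation of the C3 and C5 carbonyls gives the arene. The closest known reaction type is the ketene-trapping and aldol aromatisation of diketo-dioxinones to 6-alkyl-2,4-dihydroxybenzoates, the laboratory parallel of the aldol folding used by polyketide synthases. The benzene ring, the only ring closed, forms by a 6-(enolendo)-exo-trig aldol addition that makes the C2–C7 bond of 12, which is the arene C5–C6 bond of the target. No stereocentre is created, and the C10' centre and the Z alkene lie far from every acidic position and see only a weak base and a short period of heating. The step needs the C2-to-C7 aldol mode over the C6-to-C1 Claisen closure to an acylphloroglucinol, the C8-to-C3 aldol and O-cyclisation to pyrones: of the more acidic diketone methylenes, C4 can close no six-membered ring and C6 can reach only the poorly electrophilic ester C1, C8–H is roughly ten pKa units less acidic, and so attack of the ester-flanked C2 enolate on the C7 ketone is the one fast path, made irreversible by aromatisation. Intramolecular capture of 11 by the C5 enol oxygen is outrun by using 10 in excess.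

**Step 7**
Reactants: 13 2-(trimethylsilyl)ethyl 6-[(8Z,10R)-10-(tert-butyldimethylsilyloxy)pentadec-8-en-1-yl]-2,4-dihydroxybenzoate
Product: 15 5-[(8Z,10R)-10-hydroxypentadec-8-en-1-yl]benzene-1,3-diol, via resorcylic acid 14 (not isolated)
Conditions: Bu4NF (5 equiv), THF, rt to 45 °C; cold 1 M HCl to pH 3, extraction; crude 14 in DMF, 100 °C
Reagents that add atoms: none
Why: Fluoride attacks both silicon atoms, so that the silylethyl ester fragments to ethylene and the carboxylate (β-elimination) and the C10' silyl ether is cleaved, and the freed 2,4-dihydroxybenzoic acid then loses CO2 on warming through ipso-protonation of the carboxyl-bearing ring carbon, which is ortho and para to the two hydroxyls (thermal protodecarboxylation of a β-resorcylic acid), under conditions that do not ionise the C10' carbinol or isomerise the Z alkene.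

**Step 8**
Reactants: 15 5-[(8Z,10R)-10-hydroxypentadec-8-en-1-yl]benzene-1,3-diol
Product: 16 5-[(8Z,10R)-10-acetoxypentadec-8-en-1-yl]-1,3-phenylene diacetate
Conditions: Ac2O (5 equiv), pyridine, DMAP (cat.), CH2Cl2, 0 °C to rt
Reagents that add atoms: acetic anhydride, CC(=O)OC(C)=O
Why: DMAP-catalysed O-acetylation (nucleophilic acyl transfer) esterifies the two phenols and the secondary allylic alcohol without breaking the C10'–O bond, so the configuration is retained.

**Step 9**
Reactants: 16 5-[(8Z,10R)-10-acetoxypentadec-8-en-1-yl]-1,3-phenylene diacetate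
Product: 17 5-[(8Z,10R)-10-acetoxypentadec-8-en-1-yl]benzene-1,3-diol, that is (6R,7Z)-15-(3,5-dihydroxyphenyl)pentadec-7-en-6-yl acetate (target)
Conditions: NH4OAc (8 equiv), MeOH/H2O 4:1, rt
Reagents that add atoms: none
Why: An aryl acetate has a far better leaving group (phenoxide) than a secondary alkyl acetate, so the NH4OAc-mediated neutral methanolysis (chemoselective transesterification) should remove only the two phenolic acetates and leave the hindered C10' allylic acetate and its configuration intact.

**Compound list**
1 | (R)-oct-1-yn-3-ol | CCCCC[C@H](C#C)O | starting material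
2 | (R)-tert-butyldimethyl(oct-1-yn-3-yloxy)silane | CCCCC[C@H](C#C)O[Si](C)(C)C(C)(C)C | intermediate
3 | 8-bromooctanoic acid | OC(=O)CCCCCCCBr | starting material
4 | (R)-11-(tert-butyldimethylsilyloxy)hexadec-9-ynoic acid | CCCCC[C@H](C#CCCCCCCCC(=O)O)O[Si](C)(C)C(C)(C)C | intermediate
5 | (9Z,11R)-11-(tert-butyldimethylsilyloxy)hexadec-9-enoic acid | CCCCC[C@H](/C=C\CCCCCCCC(=O)O)O[Si](C)(C)C(C)(C)C | intermediate
6 | 2,2,6-trimethyl-4H-1,3-dioxin-4-one | CC1=CC(=O)OC(C)(C)O1 | starting material
7 | 2,2-dimethyl-6-(2-oxopropyl)-4H-1,3-dioxin-4-one | CC(=O)CC1=CC(=O)OC(C)(C)O1 | intermediate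
8 | 1-[(9Z,11R)-11-(tert-butyldimethylsilyloxy)hexadec-9-enoyl]-1H-imidazole (acyl imidazole) | CCCCC[C@H](/C=C\CCCCCCCC(=O)n1ccnc1)O[Si](C)(C)C(C)(C)C | intermediate (not isolated)
9 | 6-[(12Z,14R)-14-(tert-butyldimethylsilyloxy)-2,4-dioxononadec-12-en-1-yl]-2,2-dimethyl-4H-1,3-dioxin-4-one | CCCCC[C@H](/C=C\CCCCCCCC(=O)CC(=O)CC1=CC(=O)OC(C)(C)O1)O[Si](C)(C)C(C)(C)C | intermediate
10 | 2-(trimethylsilyl)ethanol | OCC[Si](C)(C)C | starting material
11 | (15Z,17R)-17-(tert-butyldimethylsilyloxy)docosa-1,15-diene-1,3,5,7-tetrone (acylketene) | CCCCC[C@H](/C=C\CCCCCCCC(=O)CC(=O)CC(=O)C=C=O)O[Si](C)(C)C(C)(C)C | intermediate (not isolated)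
12 | 2-(trimethylsilyl)ethyl (15Z,17R)-17-(tert-butyldimethylsilyloxy)-3,5,7-trioxodocos-15-enoate (trioxo ester) | CCCCC[C@H](/C=C\CCCCCCCC(=O)CC(=O)CC(=O)CC(=O)OCC[Si](C)(C)C)O[Si](C)(C)C(C)(C)C | intermediate (not isolated)
13 | 2-(trimethylsilyl)ethyl 6-[(8Z,10R)-10-(tert-butyldimethylsilyloxy)pentadec-8-en-1-yl]-2,4-dihydroxybenzoate | CCCCC[C@H](/C=C\CCCCCCCc1cc(O)cc(O)c1C(=O)OCC[Si](C)(C)C)O[Si](C)(C)C(C)(C)C | intermediate
14 | 2,4-dihydroxy-6-[(8Z,10R)-10-hydroxypentadec-8-en-1-yl]benzoic acid (resorcylic acid) | CCCCC[C@H](/C=C\CCCCCCCc1cc(O)cc(O)c1C(=O)O)O | intermediate (not isolated)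
15 | 5-[(8Z,10R)-10-hydroxypentadec-8-en-1-yl]benzene-1,3-diol | CCCCC[C@H](/C=C\CCCCCCCc1cc(O)cc(O)c1)O | intermediate
16 | 5-[(8Z,10R)-10-acetoxypentadec-8-en-1-yl]-1,3-phenylene diacetate | CCCCC[C@H](/C=C\CCCCCCCc1cc(OC(C)=O)cc(OC(C)=O)c1)OC(C)=O | intermediate
17 | 5-[(8Z,10R)-10-acetoxypentadec-8-en-1-yl]benzene-1,3-diol | CCCCC[C@H](/C=C\CCCCCCCc1cc(O)cc(O)c1)OC(C)=O | target

**Step count**
Total: 9 steps. Longest linear sequence: 8 steps (steps 1, 2, 3, 5, 6, 7, 8, 9 from compound 1); step 4 is a one-step branch.

**Steps most likely to fail**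

Step 6. The acylketene may be captured by its own C5 enol oxygen to give a hydroxypyrone before the alcohol reaches it, or the base treatment may divert part of the chain into the Claisen-mode closure, and the silyl ether may suffer if the dehydration needs stronger acid. The fallback sets out from 9 and comes back at 13, and it closes the benzene ring before the dioxinone is opened. Et3N in CH2Cl2 at rt should let the dioxinone C5 add to the same ketone carbon (vinylogous aldol, then dehydration) to give 5-[(8Z,10R)-10-(tert-butyldimethylsilyloxy)pentadec-8-en-1-yl]-7-hydroxy-2,2-dimethyl-4H-1,3-benzodioxin-4-one F1. This benzodioxinone is then opened with excess sodium 2-(trimethylsilyl)ethoxide (10 and NaH, THF, 0 °C to rt), which gives 13 with loss of acetone. No free acylketene and no open-chain ester exist on this path, so the pyrone and Claisen pathways are removed.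

Step 5. Proton transfer from the liberated imidazole and from the acidic product to the dianion may stall the acylation at partial conversion, with O-acylation of the enolate as a side process. The fallback sets out from 5 and comes back at 9, and it changes the acyl donor class. The acid 5 is converted (CDI, then MeNHOMe·HCl, CH2Cl2, rt) into (9Z,11R)-11-(tert-butyldimethylsilyloxy)-N-methoxy-N-methylhexadec-9-enamide F2, and this Weinreb amide is added to the dianion of 7 (LiN(i-Pr)2, THF, −78 to 0 °C). The lithium-chelated tetrahedral adduct should persist until the acidic quench, so the diketone never meets unreacted dianion, and no N–H by-product is present.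

Step 7. Fluoride cleavage of the silylethyl ester may be slow on the electron-rich bis-phenoxide, and the free allylic alcohol may condense or eliminate while the acid is heated. The fallback sets out from 9 and comes back at 15; the ester is changed at the ketene-trapping stage and the decarboxylation is run with the silyl ether in place. Thermolysis of 9 with allyl alcohol in place of 10, then Cs2CO3 as in step 6, should give prop-2-en-1-yl 6-[(8Z,10R)-10-(tert-butyldimethylsilyloxy)pentadec-8-en-1-yl]-2,4-dihydroxybenzoate F3. Pd(PPh3)4 (cat.) with morpholine in THF at rt removes the allyl group under neutral conditions and gives 6-[(8Z,10R)-10-(tert-butyldimethylsilyloxy)pentadec-8-en-1-yl]-2,4-dihydroxybenzoic acid F4. Warming in toluene at 90–100 °C decarboxylates it to 5-[(8Z,10R)-10-(tert-butyldimethylsilyloxy)pentadec-8-en-1-yl]benzene-1,3-diol F5, and Bu4NF in THF at rt then frees the carbinol to give 15.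

**Further compounds**
F1 | step 6 | 5-[(8Z,10R)-10-(tert-butyldimethylsilyloxy)pentadec-8-en-1-yl]-7-hydroxy-2,2-dimethyl-4H-1,3-benzodioxin-4-one | CCCCC[C@H](/C=C\CCCCCCCc1cc(O)cc2OC(C)(C)OC(=O)c12)O[Si](C)(C)C(C)(C)C
F2 | step 5 | (9Z,11R)-11-(tert-butyldimethylsilyloxy)-N-methoxy-N-methylhexadec-9-enamide | CCCCC[C@H](/C=C\CCCCCCCC(=O)N(C)OC)O[Si](C)(C)C(C)(C)C
F3 | step 7 | prop-2-en-1-yl 6-[(8Z,10R)-10-(tert-butyldimethylsilyloxy)pentadec-8-en-1-yl]-2,4-dihydroxybenzoate | CCCCC[C@H](/C=C\CCCCCCCc1cc(O)cc(O)c1C(=O)OCC=C)O[Si](C)(C)C(C)(C)C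
F4 | step 7 | 6-[(8Z,10R)-10-(tert-butyldimethylsilyloxy)pentadec-8-en-1-yl]-2,4-dihydroxybenzoic acid | CCCCC[C@H](/C=C\CCCCCCCc1cc(O)cc(O)c1C(=O)O)O[Si](C)(C)C(C)(C)C
F5 | step 7 | 5-[(8Z,10R)-10-(tert-butyldimethylsilyloxy)pentadec-8-en-1-yl]benzene-1,3-diol | CCCCC[C@H](/C=C\CCCCCCCc1cc(O)cc(O)c1)O[Si](C)(C)C(C)(C)C
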